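**Plan**
- **Cuts (retrosynthetic order):** (a) both O–Si bonds. (b) The C5'–C6' CH2–CH2 bond of the C32 acyl chain, which gives labdanyl hydrogen adipate 8 and C28 ω-silyloxy acid 14; each carries one extra CO2H that leaves as CO2. (c) The C15–O acyl bond, which gives alcohol 6 and adipic acid. (d) C16–C17 of 14, which gives a C16 bromo acid and a C12 Grignard reagent.
- **Enabling feature:** the acyl residue is an unbranched (CH2)31 rod. C5' and C6' are plain methylenes with no heteroatom closer than the ester C1'=O. The ring-B C7=C8 and side-chain C13=C14 bonds lie at least eight atoms from C5', so two unstabilised primary radicals have little to do but couple.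
- **Forward order:** no ring is built, because the trans-decalin (rings A/B) comes intact with (−)-copalic acid. C8=C17 is transposed through its epoxide to C7=C8/C17-OH. Silylation, ester reduction, adipoylation, anodic chain union and desilylation follow.
- **Stereochemistry:** C5, C9, C10 (ent-labdane, 5R,9S,10R in the target) and the 13E alkene come from (−)-copalic acid and are never touched. The C8 centre of the epoxide is transient.

Key step: step 9

Remark: the acyl residue is read as 32-hydroxydotriacontanoyl (C1' carbonyl plus 31 CH2), and the descriptors place the decalin in the ent-labdane series, that of (−)-copalic acid (sold as an isolated natural-product standard) and opposite to sclareol or sclareolide.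

Step 1
Reactants: 1 (−)-copalic acid, ent-labda-8(17),13E-dien-15-oic acid (5R,9R,10R)
Product: 2 isopropyl ent-labda-8(17),13E-dien-15-oate
Conditions: 2-iodopropane, K2CO3, DMF, rt to 40 °C
Reagents that add atoms: 2-iodopropane, CC(C)I
Why: SN2 O-alkylation of the potassium carboxylate touches neither alkene nor any stereocentre, and the isopropyl ester is chosen so that alkoxide exchange with Al(OiPr)3 in step 3 is degenerate.

Step 2
Reactants: 2 isopropyl ent-labda-8(17),13E-dien-15-oate
Product: 3 isopropyl (8S)-8,17-epoxy-ent-labd-13E-en-15-oate (oxirane O on the face opposite the C10 methyl)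
Conditions: mCPBA (1.1 equiv), CH2Cl2, 0 °C
Reagents that add atoms: mCPBA, O=C(OO)c1cccc(Cl)c1
Why: Prilezhaev epoxidation is chemoselective for the electron-rich 1,1-disubstituted C8=C17 bond over the ester-conjugated C13=C14 bond, and the peracid should approach opposite the axial C10 methyl group, setting a C8 centre that step 3 erases.

Step 3
Reactants: 3 isopropyl (8S)-8,17-epoxy-ent-labd-13E-en-15-oate
Product: 4 isopropyl 17-hydroxy-ent-labda-7,13E-dien-15-oate
Conditions: Al(OiPr)3 (1.5 equiv), toluene, reflux; aq. Rochelle salt work-up
Reagents that add atoms: none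
Why: In this aluminium-alkoxide-mediated epoxide-to-allylic-alcohol isomerisation (the type that converts β-pinene oxide into myrtenol), Al coordination loosens the tertiary C8–O bond and an isopropoxide ligand should remove a syn proton from the accessible C7 methylene rather than the crowded C9 methine, giving C7=C8 and the C17 carbinol with C9 untouched.

Step 4
Reactants: 4 isopropyl 17-hydroxy-ent-labda-7,13E-dien-15-oate
Product: 5 isopropyl 17-[(tert-butyldimethylsilyl)oxy]-ent-labda-7,13E-dien-15-oate
Conditions: TBSCl, imidazole, DMF, rt
Reagents that add atoms: TBSCl, CC(C)(C)[Si](C)(C)Cl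
Why: Imidazole-promoted silylation of the only free hydroxyl masks C17–OH so that C15–OH can later be acylated alone.

Step 5
Reactants: 5 isopropyl 17-[(tert-butyldimethylsilyl)oxy]-ent-labda-7,13E-dien-15-oate
Product: 6 17-[(tert-butyldimethylsilyl)oxy]-ent-labda-7,13E-dien-15-ol
Conditions: DIBAL-H (2.5 equiv), CH2Cl2, −78 to −20 °C; aq. Rochelle salt work-up
Reagents that add atoms: none
Why: DIBAL-H 1,2-reduction of the α,β-unsaturated ester gives the allylic alcohol with retention of the 13E geometry, and the silyl ether and C7=C8 are inert.

Step 6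
Reactants: 6 17-[(tert-butyldimethylsilyl)oxy]-ent-labda-7,13E-dien-15-ol; 7 adipic acid (5 equiv)
Product: 8 6-oxo-6-{[17-(tert-butyldimethylsilyloxy)-ent-labda-7,13E-dien-15-yl]oxy}hexanoic acid (labdanyl hydrogen adipate)
Conditions: EDC·HCl (1.5 equiv), DMAP (0.3 equiv), THF–CH2Cl2, 0 °C to rt; aqueous wash removes excess diacid
Reagents that add atoms: none
Why: Steglich-type carbodiimide/DMAP esterification with a fivefold excess of the symmetrical diacid statistically favours the mono-ester and leaves the second carboxyl group as the traceless handle for step 9.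

Step 7
Reactants: 9 12-bromododecan-1-ol
Product: 10 (12-bromododecyloxy)(tert-butyl)dimethylsilane
Conditions: TBSCl, imidazole, CH2Cl2, rt
Reagents that add atoms: TBSCl, CC(C)(C)[Si](C)(C)Cl
Why: Imidazole-promoted silylation of the primary alcohol removes the acidic proton, so the bromide can be turned into a Grignard reagent.

Step 8
Reactants: 10 (12-bromododecyloxy)(tert-butyl)dimethylsilane (1.5 equiv); 11 16-bromohexadecanoic acid
Product: 14 28-[(tert-butyldimethylsilyl)oxy]octacosanoic acid, via Grignard reagent 12 (not isolated), via chloromagnesium carboxylate 13 (not isolated)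
Conditions: 10, Mg, THF, 40 °C; separately 11, MeMgCl (1.0 equiv), THF, −20 °C; combine, Li2CuCl4 (3 mol%), NMP (4 equiv), −10 °C to rt; cold mildly acidic work-up (pH 3–4)
Reagents that add atoms: none
Why: Kochi-type copper-catalysed sp3–sp3 Grignard cross-coupling with the halomagnesium salt of an ω-bromo acid is an established fatty-acid chain extension, the carboxylate being inert to the organocopper species and the silyl ether to the Grignard reagent.

Step 9
Reactants: 8 labdanyl hydrogen adipate; 14 28-[(tert-butyldimethylsilyl)oxy]octacosanoic acid (4 equiv)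
Product: 17 17-[(tert-butyldimethylsilyl)oxy]-ent-labda-7,13E-dien-15-yl 32-[(tert-butyldimethylsilyl)oxy]dotriacontanoate, via acyl-side primary radical 15 (not isolated), via silyloxyheptacosyl radical 16 (not isolated)
Conditions: undivided cell, smooth Pt anode and Pt cathode, constant current about 200 mA cm−2, NaOMe (5–10 % neutralisation of total acid), MeOH–acetone 4:1, 45 °C, periodic polarity reversal, stopped while still faintly acidic
Reagents that add atoms: none
Why: Mixed Kolbe electrolysis: the carboxylates of 8 and 14 are each oxidised by one electron at the platinum anode, lose CO2 and leave the primary radicals 15 and 16, which combine in the radical-rich layer at the electrode surface to form the C5'–C6' CH2–CH2 bond while protons are reduced to H2 at the cathode. The closest known reaction type is the anodic chain extension of fatty acids with alkyl hydrogen adipates, in which esters, silyl ethers and remote isolated C=C bonds are carried through. No ring is closed and no stereocentre is created, so C5, C9, C10 and the 13E geometry only have to survive, which they should because no strong acid, base or metal that could ionise the allylic ester is present. Radical rather than cationic (Hofer–Moest) behaviour is secured by both radical carbons being unbranched CH2 groups without a donor atom in the α or β position, and by smooth Pt, high current density and low neutralisation. Cross- over homo-coupling can only be steered statistically, so the two-step acid 14 is used in fourfold excess, which should pair most of radical 15 with radical 16, and the non-polar symmetrical dimer of 16 is removed by chromatography. Chemoselectivity against C7=C8 and C13=C14 rests on the carboxylate film that screens the anode, on the inductive deactivation of both alkenes by their allylic oxygen substituents and on their distance from C5' (the nearest closure, onto C14, would be eight-membered), and the current is switched off before the acids are exhausted so that no methoxide builds up to transesterify the allylic ester.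

Step 10
Reactants: 17 bis-silyl ether of the target
Product: 18 17-hydroxy-ent-labda-7,13E-dien-15-yl 32-hydroxydotriacontanoate (target)
Conditions: HF·pyridine, pyridine–THF, 0 °C to rt
Reagents that add atoms: none
Why: Fluoride-mediated cleavage of both primary TBS ethers under buffered conditions should leave the allylic ester, both trisubstituted alkenes and all stereocentres unaffected.

**Compound list**
1 | (−)-copalic acid, ent-labda-8(17),13E-dien-15-oic acid | C/C(=C\C(=O)O)CC[C@@H]1C(=C)CC[C@@H]2C(C)(C)CCC[C@@]12C | starting material
2 | isopropyl ent-labda-8(17),13E-dien-15-oate | C/C(=C\C(=O)OC(C)C)CC[C@@H]1C(=C)CC[C@@H]2C(C)(C)CCC[C@@]12C | intermediate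
3 | isopropyl (8S)-8,17-epoxy-ent-labd-13E-en-15-oate | C/C(=C\C(=O)OC(C)C)CC[C@@H]1[C@]3(CO3)CC[C@@H]2C(C)(C)CCC[C@@]12C | intermediate
4 | isopropyl 17-hydroxy-ent-labda-7,13E-dien-15-oate | C/C(=C\C(=O)OC(C)C)CC[C@@H]1C(CO)=CC[C@@H]2C(C)(C)CCC[C@@]12C | intermediate
5 | isopropyl 17-[(tert-butyldimethylsilyl)oxy]-ent-labda-7,13E-dien-15-oate | C/C(=C\C(=O)OC(C)C)CC[C@@H]1C(CO[Si](C)(C)C(C)(C)C)=CC[C@@H]2C(C)(C)CCC[C@@]12C | intermediate
6 | 17-[(tert-butyldimethylsilyl)oxy]-ent-labda-7,13E-dien-15-ol | C/C(=C\CO)CC[C@@H]1C(CO[Si](C)(C)C(C)(C)C)=CC[C@@H]2C(C)(C)CCC[C@@]12C | intermediate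
7 | adipic acid | OC(=O)CCCCC(=O)O | starting material
8 | 6-oxo-6-{[17-(tert-butyldimethylsilyloxy)-ent-labda-7,13E-dien-15-yl]oxy}hexanoic acid | C/C(=C\COC(=O)CCCCC(=O)O)CC[C@@H]1C(CO[Si](C)(C)C(C)(C)C)=CC[C@@H]2C(C)(C)CCC[C@@]12C | intermediate
9 | 12-bromododecan-1-ol | OCCCCCCCCCCCCBr | starting material
10 | (12-bromododecyloxy)(tert-butyl)dimethylsilane | CC(C)(C)[Si](C)(C)OCCCCCCCCCCCCBr | intermediate
11 | 16-bromohexadecanoic acid | OC(=O)CCCCCCCCCCCCCCCBr | starting material
12 | 12-[(tert-butyldimethylsilyl)oxy]dodecylmagnesium bromide | CC(C)(C)[Si](C)(C)OCCCCCCCCCCCC[Mg]Br | intermediate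
13 | chloromagnesium 16-bromohexadecanoate | Cl[Mg]OC(=O)CCCCCCCCCCCCCCCBr | intermediate
14 | 28-[(tert-butyldimethylsilyl)oxy]octacosanoic acid | CC(C)(C)[Si](C)(C)OCCCCCCCCCCCCCCCCCCCCCCCCCCCC(=O)O | intermediate
15 | 5-oxo-5-(labdanyloxy)pentyl radical from 8 | C/C(=C\COC(=O)CCC[CH2])CC[C@@H]1C(CO[Si](C)(C)C(C)(C)C)=CC[C@@H]2C(C)(C)CCC[C@@]12C | intermediate
16 | 27-[(tert-butyldimethylsilyl)oxy]heptacosyl radical from 14 | [CH2]CCCCCCCCCCCCCCCCCCCCCCCCCCO[Si](C)(C)C(C)(C)C | intermediate
17 | 17-[(tert-butyldimethylsilyl)oxy]-ent-labda-7,13E-dien-15-yl 32-[(tert-butyldimethylsilyl)oxy]dotriacontanoate | C/C(=C\COC(=O)CCCCCCCCCCCCCCCCCCCCCCCCCCCCCCCO[Si](C)(C)C(C)(C)C)CC[C@@H]1C(CO[Si](C)(C)C(C)(C)C)=CC[C@@H]2C(C)(C)CCC[C@@]12C | intermediate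
18 | 17-hydroxy-ent-labda-7,13E-dien-15-yl 32-hydroxydotriacontanoate (5R,9S,10R) | C/C(=C\COC(=O)CCCCCCCCCCCCCCCCCCCCCCCCCCCCCCCO)CC[C@@H]1C(CO)=CC[C@@H]2C(C)(C)CCC[C@@]12C | target

**Total step count:** 10. **Longest linear sequence:** 8 (steps 1–6, 9, 10).

**Steps most likely to fail**

Step 9. Anodic over-oxidation of the two trisubstituted alkenes, fouling of the electrodes by waxy deposits, and statistical loss of the terpene acid to self-coupling may erode the cross-coupling. The fallback takes the electrolysis off the terpene. It sets out from 14, which is electrolysed under the same type of conditions with an excess of commercial methyl hydrogen adipate. This gives methyl 32-[(tert-butyldimethylsilyl)oxy]dotriacontanoate F1. Saponification (LiOH, THF–MeOH–H2O, warm) gives 32-[(tert-butyldimethylsilyl)oxy]dotriacontanoic acid F2. Steglich esterification of F2 with alcohol 6 (EDC·HCl, DMAP, CH2Cl2) comes back to the route at 17.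

Step 3. Proton loss from C9 instead of C7, or a 1,2-hydride shift from C17 to C8, may compete with the wanted elimination. The fallback sets out from 2 and avoids the epoxide. Riley-type allylic hydroxylation (catalytic SeO2, t-BuOOH, CH2Cl2) of the electron-rich C8=C17 alkene should give isopropyl (7S)-7-hydroxy-ent-labda-8(17),13E-dien-15-oate F3, with the OH axial and anti to the C10 methyl. A rhenium-oxo-catalysed 1,3-transposition of the allylic alcohol (Ph3SiOReO3, Et2O, 0 °C) should then drain F3 to the more substituted alkene and primary alcohol. This comes back to the route at 4.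

Step 8. Poor solubility of the magnesium carboxylate, with Wurtz-type self-coupling or reduction of the Grignard reagent, may stall the sp3–sp3 coupling. The fallback replaces it by olefination and hydrogenation, and sets out from 11 and 10.
- Compound 11 and PPh3 (MeCN, reflux) give (15-carboxypentadecyl)triphenylphosphonium bromide F4.
- Compound 10 undergoes Kornblum-type oxidation with trimethylamine N-oxide (DMSO, rt to 50 °C) to give 12-[(tert-butyldimethylsilyl)oxy]dodecanal F5.
- Wittig reaction of F4 (NaHMDS, 2.1 equiv, THF, −78 °C to rt) with F5 gives (Z)-28-[(tert-butyldimethylsilyl)oxy]octacos-16-enoic acid F6.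
- Hydrogenation of F6 (H2, Pd/C, EtOAc) comes back to the route at 14.

**Further compounds**
F1 | step 9 | methyl 32-[(tert-butyldimethylsilyl)oxy]dotriacontanoate | COC(=O)CCCCCCCCCCCCCCCCCCCCCCCCCCCCCCCO[Si](C)(C)C(C)(C)C
F2 | step 9 | 32-[(tert-butyldimethylsilyl)oxy]dotriacontanoic acid | OC(=O)CCCCCCCCCCCCCCCCCCCCCCCCCCCCCCCO[Si](C)(C)C(C)(C)C
F3 | step 3 | isopropyl (7S)-7-hydroxy-ent-labda-8(17),13E-dien-15-oate | C/C(=C\C(=O)OC(C)C)CC[C@@H]1C(=C)[C@@H](O)C[C@@H]2C(C)(C)CCC[C@@]12C
F4 | step 8 | (15-carboxypentadecyl)triphenylphosphonium bromide | [Br-].OC(=O)CCCCCCCCCCCCCCC[P+](c1ccccc1)(c1ccccc1)c1ccccc1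
F5 | step 8 | 12-[(tert-butyldimethylsilyl)oxy]dodecanal | CC(C)(C)[Si](C)(C)OCCCCCCCCCCCC=O
F6 | step 8 | (Z)-28-[(tert-butyldimethylsilyl)oxy]octacos-16-enoic acid | CC(C)(C)[Si](C)(C)OCCCCCCCCCCC/C=C\CCCCCCCCCCCCCCC(=O)O
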